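| flask | substrate | partner A | partner B | remark | time |
|---|---|---|---|---|---|
| larch | 0.50 M | 0.90 M | 0.45 M | run made earlier |  |
| maple | 0.50 M | 0.90 M | 0.68 M | run made earlier |  |
| birch | 0.25 M | 0.90 M | 0.90 M | run made earlier |  |
| flask | 0.50 M | 0.900 M | 0.900 M |  | 10 d |

| run | time / d | target / % | open intermediate / % | substrate / % |
|---|---|---|---|---|
| larch | 1.25 | 2.2 | 13.7 | 84.9 |
| larch | 2.50 | 5.6 | 10.5 | 84.7 |
| larch | 4.00 | 6.2 | 8.5 | 84.7 |
| larch | 5.00 | 7.6 | 8.4 | 84.2 |
| larch | 6.00 | 7.6 | 8.1 | 84.9 |
| larch | 8.00 | 8.3 | 7.2 | 83.6 |
| maple | 0.625 | 1.0 | 17.7 | 80.8 |
| maple | 1.04 | 3.2 | 18.7 | 77.5 |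
| maple | 1.67 | 6.4 | 18.3 | 74.4 |
| maple | 3.00 | 10.7 | 14.4 | 73.5 |
| maple | 5.00 | 14.6 | 12.8 | 72.3 |
| maple | 8.00 | 15.9 | 10.4 | 73.7 |
| birch | 0.625 | 2.5 | 23.7 | 72.2 |
| birch | 1.25 | 7.4 | 27.4 | 65.2 |
| birch | 2.50 | 17.0 | 25.7 | 57.3 |
| birch | 4.00 | 24.1 | 22.1 | 54.3 |
| birch | 8.00 | 30.0 | 17.3 | 52.3 |

(readings scatter by 0.5 percentage points)

- which holds at 10 d: what has brought the reaction to rest, or that it has not come to rest (forward and back rates have come level / it is still moving / the partner A has run out first / all of the substrate has reacted)
- amount of target at 10 d, in percent of the substrate charged
- amount of open intermediate at 10 d, in percent of the substrate charged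

- the numbers in the tables scatter by 0.5 percentage points (one standard deviation)
- the reaction counts as stopped when no species that holds the substrate changes by six tenths of a point or more over the second half of the time

The ratio of extra substrate converted to extra partner B charged can set the next charge: the larch and maple runs hold the same substrate and partner A, differ in partner B, and their substrate readings go flat within the scatter of 0.5 percentage points. Averaged over the late readings, the larch run has converted 0.0788 M of substrate and the maple run 0.134 M, which gives m = 0.241, the marginal capture: extra substrate converted per extra partner B charged, with substrate and partner A held at these charges. Waiting promises little, since larch substrate reads 84.7% at 2.50 d and 84.9% at 6.00 d. The next flask therefore keeps substrate and partner A and raises partner B to 0.900 M, where m carried from the maple run gives 0.187 M converted, or 37.4% of the charge, to be shared between target and open intermediate. Flat substrate is not rest, however: in the maple run, between 5.00 d and 8.00 d, substrate reads 72.3% and then 73.7% without falling, while open intermediate drops from 12.8% to 10.4% and target climbs from 14.6% to 15.9%, so this reckoning expects the flask to be still moving at 10 d.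

The forecast gives 24% of target and 13% of open intermediate and holds that it is still moving: “From 5 to 10 d, target should therefore still gain about 2–3 points and I lose about 2, which exceeds 0.6.”

The flask gives 25.0% of target and 14.1% of open intermediate, and it is still moving; with 60.9% of its substrate left, it has converted 0.196 M against the 0.187 M reckoned.

    partner B + partner A → second intermediate (k = 0.131 /M/h)
    substrate + partner B → open intermediate (k = 0.0426 /M/h)
    2 second intermediate → homo product (k = 0.0150 /M/h)
    open intermediate + second intermediate ⇌ target (K = 21.0 /M, k = 0.0283 /M/h)

Partner B is the limiting reagent: in the flask it stands at 0.284% of its charge at 5.00 d and 0% at 10.0 d, and the same flask with partner B held at its charge converts >99.9% of the substrate against 39.1%, so the shrinking supply of partner B is the main reason substrate remains. Beyond the maple run, the flask's capture is 0.279 against m of 0.241. For the neighbour flask with 2.2 M of partner B, m gives 0.500 M converted against 0.50 M charged, and that flask keeps 0.0151% of its substrate, with 36.4% of its partner B left.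

(The earlier runs and the new flask were generated by integration with made-up constants.)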